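**Assumption:** the target SMILES has no stereocentre and no stereo-axis, so the achiral compound itself is the "single enantiomer"; apigenin and genkwanin are taken as commercial.

**Retrosynthetic overview**
1. Last operation: global hydrogenolysis of three O-benzyl groups of a tri-O-benzyl biflavone ether.
2. Key disconnection: the diaryl ether is cut on its electron-rich, doubly ortho-flanked side (C6''–O), not at the activated C4'–O bond that invites an early SNAr on a benzaldehyde. Two intact flavones are joined late by Ullmann coupling: a 6-iodoflavone (electrophile) and genkwanin (4'-OH nucleophile).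
3. The 6-iodoflavone comes from apigenin by 7,4'-di-O-benzylation, C6–H iodination steered by the hydrogen-bonded 5-OH, then 5-O-benzylation.
4. Ring formation: none. Both chromone ring systems are bought complete (apigenin, genkwanin); the route forges only one C–I bond and one C–O bond on the skeleton.

**Route**

Step 1
Reactants: 1 apigenin
Product: 3 7,4'-di-O-benzylapigenin [7-(benzyloxy)-2-(4-benzyloxyphenyl)-5-hydroxychromen-4-one], via 7-O-benzylapigenin 2 (not isolated)
Conditions: BnBr (2.2 equiv), K2CO3 (2.5 equiv), DMF, 25 °C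
Reagents that add atoms: benzyl bromide, BrCc1ccccc1
Why: Williamson ether synthesis in which the 7-OH (a vinylogous acid) reacts first and the 4'-OH second, while the 5-OH is held in a hydrogen bond to C4=O and stays free with about two equivalents of BnBr; no stereocentre is formed.

Step 2
Reactants: 3 7,4'-di-O-benzylapigenin
Product: 4 6-iodo-7,4'-di-O-benzylapigenin [7-(benzyloxy)-2-(4-benzyloxyphenyl)-5-hydroxy-6-iodochromen-4-one]
Conditions: BnMe3N+ ICl2− (1.05 equiv), CaCO3, CH2Cl2–MeOH (5:2), 25 °C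
Reagents that add atoms: benzyltrimethylammonium dichloroiodate, C[N+](C)(C)Cc1ccccc1.Cl[I-]Cl
Why: Electrophilic aromatic iodination in which the free, chelated 5-OH of a 5-hydroxy-7-alkoxyflavone directs the mild iodonium donor to its only open ortho position C6 (5,7-dialkoxyflavones go to C8 instead), CaCO3 takes up the HCl, and the B ring is deactivated by the chromone.

Step 3
Reactants: 4 6-iodo-7,4'-di-O-benzylapigenin
Product: 5 6-iodo-5,7,4'-tri-O-benzylapigenin [5,7-bis(benzyloxy)-2-(4-benzyloxyphenyl)-6-iodochromen-4-one]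
Conditions: BnBr (2 equiv), K2CO3 (3 equiv), DMF, 70 °C
Reagents that add atoms: benzyl bromide, BrCc1ccccc1
Why: Williamson ether synthesis under forcing conditions, where heat breaks the 5-OH to C4=O chelate and capping this ortho-iodophenol removes an acidic site that would otherwise give an unreactive, copper-binding phenoxide in the coupling.

Step 4
Reactants: 5 6-iodo-5,7,4'-tri-O-benzylapigenin; 6 genkwanin (1.5 equiv)
Product: 7 5'',7'',4'''-tri-O-benzylneocryptomerin [5,7-bis(benzyloxy)-2-(4-benzyloxyphenyl)-6-[4-(5-hydroxy-7-methoxy-4-oxochromen-2-yl)phenoxy]chromen-4-one]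
Conditions: CuI (20 mol%), picolinic acid (40 mol%), K3PO4 (3 equiv), 4 Å MS, DMSO, 100 °C, Ar
Reagents that add atoms: none
Why: Ullmann-type diaryl ether synthesis with monovalent copper, in which the picolinate-ligated copper phenoxide of the unhindered, more acidic 4'-OH of 6 couples with the aryl iodide under a ligand system developed for ortho-hindered partners, while the chelated 5-OH of 6 is too hindered and too weakly nucleophilic to compete.

Step 5
Reactants: 7 5'',7'',4'''-tri-O-benzylneocryptomerin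
Product: 8 neocryptomerin
Conditions: H2 (1 atm), 10% Pd/C, THF–MeOH (1:1), 25 °C
Reagents that add atoms: none
Why: Catalytic hydrogenolysis of benzyl ethers cleaves the three benzylic C–O bonds at 1 atm, while the vinylogous-ester C2=C3 bonds, the 7-methyl ether and the diaryl ether are inert under these conditions.

**Compound list**
1 | apigenin, 5,7-dihydroxy-2-(4-hydroxyphenyl)-4H-chromen-4-one | O=c1cc(-c2ccc(O)cc2)oc2cc(O)cc(O)c12 | starting material
2 | 7-O-benzylapigenin, 7-(benzyloxy)-5-hydroxy-2-(4-hydroxyphenyl)-4H-chromen-4-one (forms in the flask in step 1) | O=c1cc(-c2ccc(O)cc2)oc2cc(OCc3ccccc3)cc(O)c12 | intermediate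
3 | 7,4'-di-O-benzylapigenin, 7-(benzyloxy)-2-[4-(benzyloxy)phenyl]-5-hydroxy-4H-chromen-4-one | O=c1cc(-c2ccc(OCc3ccccc3)cc2)oc2cc(OCc3ccccc3)cc(O)c12 | intermediate
4 | 6-iodo-7,4'-di-O-benzylapigenin, 7-(benzyloxy)-2-[4-(benzyloxy)phenyl]-5-hydroxy-6-iodo-4H-chromen-4-one | O=c1cc(-c2ccc(OCc3ccccc3)cc2)oc2cc(OCc3ccccc3)c(I)c(O)c12 | intermediate
5 | 6-iodo-5,7,4'-tri-O-benzylapigenin, 5,7-bis(benzyloxy)-2-[4-(benzyloxy)phenyl]-6-iodo-4H-chromen-4-one | O=c1cc(-c2ccc(OCc3ccccc3)cc2)oc2cc(OCc3ccccc3)c(I)c(OCc3ccccc3)c12 | intermediate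
6 | genkwanin, 5-hydroxy-2-(4-hydroxyphenyl)-7-methoxy-4H-chromen-4-one | COc1cc(O)c2c(=O)cc(-c3ccc(O)cc3)oc2c1 | starting material
7 | 5'',7'',4'''-tri-O-benzylneocryptomerin, 5,7-bis(benzyloxy)-2-[4-(benzyloxy)phenyl]-6-[4-(5-hydroxy-7-methoxy-4-oxo-4H-chromen-2-yl)phenoxy]-4H-chromen-4-one | COc1cc(O)c2c(=O)cc(-c3ccc(Oc4c(OCc5ccccc5)cc5oc(-c6ccc(OCc7ccccc7)cc6)cc(=O)c5c4OCc4ccccc4)cc3)oc2c1 | intermediate
8 | neocryptomerin, 5,7-dihydroxy-6-[4-(5-hydroxy-7-methoxy-4-oxo-4H-chromen-2-yl)phenoxy]-2-(4-hydroxyphenyl)-4H-chromen-4-one | COc1cc(O)c2c(=O)cc(-c3ccc(Oc4c(O)cc5oc(-c6ccc(O)cc6)cc(=O)c5c4O)cc3)oc2c1 | target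

**Step count and risks**
Total step count: 5. Longest linear sequence: 5 steps (1 → 3 → 4 → 5 → 7 → 8); genkwanin 6 enters unchanged in step 4.

Most likely to fail, in order:

**Step 4 (Ullmann union of the two flavones).** The aryl iodide is electron-rich and flanked by two benzyloxy groups, so slow coupling and hydrodeiodination to tri-O-benzylapigenin are the main threats. The fallback reverses the polarity of the ether formation and builds the second pyranone afterwards; it sets out from 5 and comes back at 7.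
- Miyaura borylation of 5 (B2pin2, PdCl2(dppf), KOAc, dioxane, 90 °C) gives the 6-pinacolboronate of tri-O-benzylapigenin F1.
- Oxidation (NaBO3·4H2O, THF–H2O, 25 °C) gives 5,7,4'-tri-O-benzylscutellarein F2, which now acts as the nucleophile.
- SNAr on commercial 4-fluorobenzaldehyde (K2CO3, DMF, 100 °C) gives the 6-O-(4-formylphenyl) ether F3.
- Pyrrolidine-mediated aldol condensation and oxa-Michael closure with commercial 2',6'-dihydroxy-4'-methoxyacetophenone (EtOH, 70 °C) gives the racemic 5-hydroxy-7-methoxyflavanone F4.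
- Dehydrogenation with I2 (10 mol%) in DMSO at 120 °C gives 7.

**Step 2 (C6–H iodination).** Iodination at C8 or 6,8-di-iodination would erode the yield. The fallback avoids C–H iodination by buying the C6 oxygen in commercial scutellarein (5,6,7,4'-tetrahydroxyflavone); it sets out from 6 and comes back at 8.
- Genkwanin 6 is triflated at its unchelated 4'-OH (PhNTf2, K2CO3, DMF, 25 °C) to genkwanin 4'-O-triflate F5.
- Scutellarein is benzylated at its two most acidic hydroxyls (BnBr 2.1 equiv, K2CO3, DMF, Ar, 25 °C) to 7,4'-di-O-benzylscutellarein F6.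
- Pd-catalysed C–O coupling of the electron-poor triflate with the free 6-OH, the 5-OH being chelated (Pd(OAc)2, 2-di-tert-butylphosphino-2',4',6'-triisopropylbiphenyl, K3PO4, toluene, 100 °C), gives 7'',4'''-di-O-benzylneocryptomerin F7.
- Hydrogenolysis as in step 5 gives 8.

**Step 3 (benzylation of the chelated 5-OH).** This hydroxyl is chelated and flanked by iodine, so alkylation may stall or need heat that costs iodide. The fallback changes the protecting-group plan and the endgame; it sets out from 4 and comes back at 8.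
- The small electrophile MeI (Cs2CO3, DMF, 50 °C) caps the 5-OH to give 7-(benzyloxy)-2-[4-(benzyloxy)phenyl]-6-iodo-5-methoxychromen-4-one F8.
- Ullmann coupling with 6 under the conditions of step 4 gives 5''-O-methyl-7'',4'''-di-O-benzylneocryptomerin F9.
- BCl3 (CH2Cl2, −78 to 0 °C) removes both benzyl groups and, by chelation to C4''=O, only the peri 5''-methyl group, sparing the unchelated 7-OMe, to give 8.

**Further compounds**
F1 | step 4 | 5,7-bis(benzyloxy)-2-[4-(benzyloxy)phenyl]-6-(4,4,5,5-tetramethyl-1,3,2-dioxaborolan-2-yl)-4H-chromen-4-one | O=c1cc(-c2ccc(OCc3ccccc3)cc2)oc2cc(OCc3ccccc3)c(B3OC(C)(C)C(C)(C)O3)c(OCc3ccccc3)c12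
F2 | step 4 | 5,7,4'-tri-O-benzylscutellarein, 5,7-bis(benzyloxy)-2-[4-(benzyloxy)phenyl]-6-hydroxy-4H-chromen-4-one | O=c1cc(-c2ccc(OCc3ccccc3)cc2)oc2cc(OCc3ccccc3)c(O)c(OCc3ccccc3)c12
F3 | step 4 | 4-({5,7-bis(benzyloxy)-2-[4-(benzyloxy)phenyl]-4-oxo-4H-chromen-6-yl}oxy)benzaldehyde | O=Cc1ccc(Oc2c(OCc3ccccc3)cc3oc(-c4ccc(OCc5ccccc5)cc4)cc(=O)c3c2OCc2ccccc2)cc1
F4 | step 4 | racemic 5,7-bis(benzyloxy)-2-[4-(benzyloxy)phenyl]-6-[4-(5-hydroxy-7-methoxy-4-oxochroman-2-yl)phenoxy]-4H-chromen-4-one | COc1cc(O)c2c(c1)OC(CC2=O)c1ccc(Oc3c(OCc4ccccc4)cc4oc(-c5ccc(OCc6ccccc6)cc5)cc(=O)c4c3OCc3ccccc3)cc1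
F5 | step 2 | genkwanin 4'-O-triflate, 4-(5-hydroxy-7-methoxy-4-oxo-4H-chromen-2-yl)phenyl trifluoromethanesulfonate | COc1cc(O)c2c(=O)cc(-c3ccc(OS(=O)(=O)C(F)(F)F)cc3)oc2c1
F6 | step 2 | 7,4'-di-O-benzylscutellarein, 7-(benzyloxy)-2-[4-(benzyloxy)phenyl]-5,6-dihydroxy-4H-chromen-4-one | O=c1cc(-c2ccc(OCc3ccccc3)cc2)oc2cc(OCc3ccccc3)c(O)c(O)c12
F7 | step 2 | 7'',4'''-di-O-benzylneocryptomerin, 7-(benzyloxy)-2-[4-(benzyloxy)phenyl]-5-hydroxy-6-[4-(5-hydroxy-7-methoxy-4-oxo-4H-chromen-2-yl)phenoxy]-4H-chromen-4-one | COc1cc(O)c2c(=O)cc(-c3ccc(Oc4c(OCc5ccccc5)cc5oc(-c6ccc(OCc7ccccc7)cc6)cc(=O)c5c4O)cc3)oc2c1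
F8 | step 3 | 7-(benzyloxy)-2-[4-(benzyloxy)phenyl]-6-iodo-5-methoxy-4H-chromen-4-one | COc1c(I)c(OCc2ccccc2)cc2oc(-c3ccc(OCc4ccccc4)cc3)cc(=O)c12
F9 | step 3 | 5''-O-methyl-7'',4'''-di-O-benzylneocryptomerin, 7-(benzyloxy)-2-[4-(benzyloxy)phenyl]-6-[4-(5-hydroxy-7-methoxy-4-oxo-4H-chromen-2-yl)phenoxy]-5-methoxy-4H-chromen-4-one | COc1cc(O)c2c(=O)cc(-c3ccc(Oc4c(OCc5ccccc5)cc5oc(-c6ccc(OCc7ccccc7)cc6)cc(=O)c5c4OC)cc3)oc2c1
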